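If two flasks get the same partner and second substrate but differ in starting material, carry over first what a unit of partner paid in target.

| flask | starting material | coupling partner | second substrate | remark | time |
|---|---|---|---|---|---|
| Monday's | 0.075 M | 0.045 M (fed, over 10 min) | 0.025 M | run made earlier |  |
| flask | 0.050 M | 0.0450 M (fed, over 10 min) | 0.0250 M |  | 4.0 h |

- Monday's (time / min: target / %, starting material / %): 2.00: 0.3, 99.0; 4.00: 2.9, 96.6; 6.00: 5.8, 94.6; 12.0: 17.4, 82.2; 25.0: 29.0, 71.0

(each reading ± 0.5 percentage points)

- the earlier runs were read with a standard deviation of 0.5 percentage points

- the target in the flask at 4.0 h, as a percentage of the starting material charged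
- the starting material in the flask at 4.0 h, as a percentage of the starting material charged
- concentration of coupling partner at 4.0 h, in M

Monday's last reading looks odd. Target and starting material add up to 100 % of the charge, so the starting material is accounted for. Yet 0.045 M of partner went in over 10 min, and the target at 25.0 min is 0.0217 M, about half of that partner, if one partner goes into each target. The other 0.0232 M appears in no reading. That gap is close to the second substrate charge, so I suspect a second taker.

The new flask has the same partner and second substrate charges, so I freeze the split as read from Monday's last reading: φ = 0.483, the target formed per unit of partner charged. In the new flask the partner is the limiting reagent, with 0.0450 M against 0.050 M of starting material. My reckoning is φ times 0.0450 M over 0.050 M, which gives 43.5 % target and 56.5 % starting material. I treat that estimate for the new flask as low, since Monday's target gained 12 points over its last interval and the readings stop at 25.0 min, well before 4.0 h.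

The forecast differs slightly, with 42 % target, 58 % starting material and 5.000 × 10⁻⁴ M partner, and it says the rest of the partner went most likely to “the second substrate, which competes and is the faster consumer”.

The flask gives 51.6 % target, 48.4 % starting material and 0.00121 M partner.

    starting material + coupling partner ⇌ target (K = 978 /M, k = 0.0179 /M/s)
    second substrate + coupling partner ⇌ second product (K = 30.6 /M, k = 0.0976 /M/s)
    coupling partner ⇌ dormant form (K = 13.0, k = 4.67 × 10⁻⁴ /s)

My reckoning falls 8.1 points short: the flask's partner yield at 4.00 h is 0.573, more than φ. The flask's second substrate stands at 96.4 % of its own charge, and the flask holds 0.0171 M of dormant form against 8.96 × 10⁻⁴ M of second product. A neighbour flask keeps the same partner and second substrate charges but has 0.20 M of starting material, and φ gives it 10.9 % target. That neighbour holds 19.9 % target, with 80.1 % of its starting material left.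

Readings and results are simulated with made-up constants, and the scatter is random.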